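Amounts first: 0.20 M of substrate is in solution, and 0.240 M of solid reagent stands undissolved, entering as partner through a slow dissolution.

    substrate + partner ⇌ target (K1 = 4.4 M⁻¹, k1 = 7.8 × 10⁻⁴ M⁻¹ s⁻¹, Ea1 = 71.0 kJ mol⁻¹, ΔH1 = −59.0 kJ mol⁻¹)
    substrate + partner ⇌ isomer of the product (K2 = 11 M⁻¹, k2 = 4.4 × 10⁻⁴ M⁻¹ s⁻¹, Ea2 = 89.0 kJ mol⁻¹, ΔH2 = −19.0 kJ mol⁻¹)
    partner → decomposed reagent (k3 = 3.5 × 10⁻⁴ s⁻¹, Ea3 = 103 kJ mol⁻¹)
    solid reagent ⇌ partner, rate k4*(cs4 - [partner]) while solid is left; crystals form when [partner] > cs4 (cs4 = 0.18 M, k4 = 2.8 × 10⁻⁵ s⁻¹)
    (constants at 90 °C)

| setting | Saturday's | Wednesday's | Tuesday's | Sunday's |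
|---|---|---|---|---|
| substrate | 0.20 M | 0.20 M | 0.20 M | 0.20 M |
| solid reagent | 0.240 M | 0.240 M | 0.240 M | 0.240 M |
| temperature | 105 °C | 120 °C | 75 °C | 90 °C |
| time | 8.0 h | 8.0 h | 8.0 h | 8.0 h |

- the flask with the highest amount of target, in percent of the substrate charged ("all alike" if they lie within 1.5 percentage points) (Saturday's / Wednesday's / Tuesday's / Sunday's / all alike)
- final target, as a percentage of the substrate charged, in Saturday's
- final target, as a percentage of the substrate charged, in Wednesday's
- final target, as a percentage of the substrate charged, in Tuesday's
- final target, as a percentage of the substrate charged, in Sunday's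

- as a solid, counted per litre of solution: solid reagent
- all constants are for 90 °C and move with temperature by the activation energies and enthalpies
- at the start none of the solid reagent is in solution

My own reckoning builds Tuesday's flask one process at a time. While [partner] is small against 0.18 M, the solid feeds at 0.0181 M h⁻¹, which over 8.0 h delivers 0.145 M. With the main step by itself, and each dissolved partner caught by substrate, the reckoning turns that feed into 72.6% target.

Now add decomposition. Scaled to 75 °C, it removes partner at 0.290 h⁻¹. The main step, with substrate held at its charge and so pseudo-first-order in partner, removes it at 0.204 h⁻¹. Target's share of the race is 41.3%, which lowers the number to 30.0%.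

Then come the rest. The isomer step adds 0.0890 h⁻¹, and the slowing of dissolution as [partner] rises adds 0.1 h⁻¹. The sum gives 1.46 h: the lifetime of dissolved partner, the inverse of the sum of its first-order losses. This lifetime is shorter than the run, so the reckoning puts partner in a resting state at feed times lifetime, 0.0265 M. Target also flows back, with a lifetime of 10.0 h, longer than the run. So the reckoning lets target climb exponentially towards the equilibrium constant 10.2 M⁻¹ times that level, 27.1% of the charge. Starting the climb one partner lifetime late gives 13.0% at 8.0 h. Warming speeds decomposition 59 times across the range against 17 for the main step, and the equilibrium constant of the main step falls to 4.4 M⁻¹ at 90 °C. The reckoning therefore expects the warmer flasks lower, and stops there.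

The forecast names Tuesday's, with 13.5% there, 4.7% in Sunday's, 0.7% in Saturday's and 0.1% in Wednesday's, saying that “partner survives longer and the reverse reaction is slow”. Its Tuesday's figure stands above mine.

The simulation gives Tuesday's first, with 12.6%, then 4.56% in Sunday's, 0.709% in Saturday's and 0.104% in Wednesday's. In Tuesday's at 8.00 h, [partner] reads 0.0320 M, above the level of 0.0265 M from the lifetime. Decomposition there uses partner 1.8 times as fast as the forward step to target. Tuesday's read at 15 h has solid at 4.92% of its charge, and the same lifetime gives 20.1%; the computed value is 19.5%.

All constants are made up, and the outcome is calculated.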